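1. At early times, by hand, the fraction of the electrophile that has reacted grows in a straight line: it is close to E = k·c·t, with k a constant still to be read, c the nucleophile charge and t the time.

in all of them: electrophile 0.050 M
- elm: nucleophile 0.074 M; run made earlier
- ash: nucleophile 0.17 M; run made earlier
- alder: nucleophile 0.32 M; run made earlier
- beta: nucleophile 0.0900 M; time 30 h
- delta: nucleophile 0.180 M; time 30 h
- zeta: nucleophile 0.360 M; time 30 h

| run | time / h | electrophile / % | target / % |
|---|---|---|---|
| elm | 1.50 | 95.9 | 2.0 |
| elm | 3.00 | 94.8 | 4.8 |
| elm | 6.00 | 91.4 | 9.1 |
| elm | 12.0 | 82.7 | 16.9 |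
| elm | 20.0 | 73.1 | 26.1 |
| ash | 1.50 | 94.3 | 7.1 |
| ash | 3.00 | 87.3 | 11.2 |
| ash | 6.00 | 80.0 | 19.2 |
| ash | 12.0 | 65.5 | 34.8 |
| ash | 20.0 | 50.8 | 47.0 |
| alder | 4.00 | 75.7 | 24.4 |
| alder | 8.00 | 56.1 | 42.8 |
| alder | 12.0 | 44.6 | 54.9 |
| alder | 15.0 | 37.2 | 62.5 |
| alder | 20.0 | 26.2 | 72.3 |

(standard deviation of a reading: 1 percentage point)

- the earlier runs were read with a standard deviation of 1 percentage point

* part of the electrophile that has reacted at the end, beta
* part of the electrophile that has reacted at the end, delta
* part of the electrophile that has reacted at the end, zeta
* what raising the concentration of nucleophile from its lowest to its highest value here does to the part of the electrophile that has reacted (changes below 5 percentage points count as none) (no change / it falls / it rises)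

2. Later, what is left keeps losing the same share per hour, as long as the nucleophile stays near its charge (the pseudo-first-order picture). So the fraction left is exp(−E), which joins the early line for small E.

3. The alder run left 26.2% at 20.0 h, so k reads 0.209 /M/h. This reach constant, the E a flask earns per molar hour of nucleophile, carries the scatter of that reading.

4. Nucleophile: by hand, doubling the charge at a fixed time doubles E. At 12.0 h, E says 34.7% reacted for ash and 55.2% for alder; the readings give 34.5% and 55.4%.

5. Time: by hand, it acts on E just as the charge does. For alder at 4.00 h, E says 23.5%; the reading gives 24.3%.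

6. Electrophile: it does not appear in E, so by hand it does nothing. Elm, ash and alder were charged alike with 0.050 M, so they cannot test this.

7. At 30 h, E is 0.565 for beta, 1.13 for delta and 2.26 for zeta. Your reckoning is therefore 43.2%, 67.7% and 89.6% reacted.

8. The forecast says 40.7%, 65.6% and 88.9%, a little lower than your figures: “Conversion therefore rises strongly with nucleophile.”

The flask gives 38.2% for beta, 63.1% for delta and 87.9% for zeta, each within the forecast's tolerance and below E's figure; from beta to zeta the part reacted goes up by 50 points, so the answer on the trend is: it rises.

electrophile + nucleophile → acid set free + target (k = 0.00390 /M/min); nucleophile + acid set free ⇌ protonated nucleophile, settled at all times (K = 300 /M); acid set free → by-product carried off (k = 6.10 × 10⁻⁴ /min) Recharge delta with 0.085 M of electrophile: E stays 1.13 and still says 67.7%, yet that flask stands at 57.0%. At 30 h beta, delta and zeta have not come to rest: each stands lower than it does later. Ten times the time makes beta's E 5.65, which says 99.6%, but beta reaches 90.8%, with 9.16% of its electrophile left. That stay adds 53 points to beta, 37 points to delta and 12 points to zeta, which ends at 100%.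

(All runs come from a simulation for substances that don't exist, noise included.)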